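The plan rests on cutting the five-membered furanone ring (O1, C2, C3, C3a, C7a) away from the spiro carbon C2. That ring ties C2 to the phloroglucinol ring through O1–C7a and C3–C3a. C7a and C3a are neighbouring arene carbons, which is the pair an aryne offers. In one operation a tertiary alkoxide and its geminal methyl ester are joined to 3,5-bis(benzyloxy)benzyne, making both bonds and the ring without touching the stereocentre. The precursor is an enantiopure, kaempferol-derived methyl 9-hydroxy-8-methoxy-8-aryl-8,9-dihydrofuro[2,3-h]chromen-4-one-9-carboxylate. Its hemiketal is masked as a methyl ketal and its phenols as benzyl ethers. It is obtained by methanolytic ring transposition of a hydroxylated 9-aroyl lactone.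

Key step: step 14

Atom labels: unprimed locants belong to the benzofuran-3(2H)-one half (O1, spiro C2, C3, C3a to C7a). Primed locants belong to the furo[2,3-h]chromen-4-one half (O1' to C6', O7', C8', C9' = C2). Before the spiro ring exists the same two carbons are called C8 and C9.

Design remark 1: the ketal has to be made in methanolic acid. The phenols are therefore carried as acid-stable benzyl ethers, also on the aryne, rather than as acetal-type ethers, which would be lost first at the peri 5-oxygen.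

Design remark 2: the 7-oxygen and the future ester are held together as an aryl lactone. This saves a protecting group and an esterification. It also makes the C9 enolate coplanar with the arene, so that acylation and hydroxylation are not blocked by the two ortho substituents.

Assumption 1: the hemiketal carbon C8' epimerises through the ring-opened 7'-hydroxy ketone. Its configuration is taken to be the thermodynamic one drawn for the target (aryl syn to O1, OH syn to and hydrogen-bonded with C3=O).

Assumption 2: the sense of induction in step 9 cannot be derived from existing models for this enolate. The enantiomer of the ligand is chosen so that the check on 17 (X-ray or ECD) shows the 9R carbinol.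

Step 1
Reactants: 1 kaempferol
Product: 2 kaempferol 3,5,7,4'-tetraacetate
Conditions: Ac2O, pyridine, rt to 60 °C
Reagents that add atoms: acetic anhydride, CC(=O)OC(C)=O
Why: Exhaustive pyridine-catalysed O-acetylation also acylates the chelated 5-OH on warming and turns the four phenols into esters that can be told apart by leaving-group ability.

Step 2
Reactants: 2 kaempferol 3,5,7,4'-tetraacetate
Product: 4 7-O-allylkaempferol 3,5,4'-triacetate, via 7-hydroxy triacetate 3 (not isolated)
Conditions: PhSH, imidazole (cat.), NMP, 0 °C to rt; then allyl bromide, K2CO3, rt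
Reagents that add atoms: allyl bromide, C=CCBr
Why: Imidazole-catalysed thiolysis removes only the 7-acetate because the 7-phenoxide, a vinylogous carboxylate of the C4 carbonyl, is the best leaving group, and the freed phenol undergoes Williamson etherification in the same pot.

Step 3
Reactants: 4 7-O-allylkaempferol 3,5,4'-triacetate
Product: 6 7-O-allyl-3,5,4'-tri-O-benzylkaempferol, via 7-O-allylkaempferol 5 (not isolated)
Conditions: K2CO3, MeOH–THF, rt, under argon; evaporate; BnBr (excess), K2CO3, DMF, 80 °C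
Reagents that add atoms: benzyl bromide, BrCc1ccccc1
Why: Base-catalysed transesterification frees the three remaining phenols, and Williamson benzylation with excess bromide at 80 °C also alkylates the hydrogen-bonded 5-OH, the allyl ether being inert to both operations.

Step 4
Reactants: 6 7-O-allyl-3,5,4'-tri-O-benzylkaempferol
Product: 7 8-allyl-3,5,4'-tri-O-benzylkaempferol (free 7-OH)
Conditions: N,N-diethylaniline, 200 °C
Reagents that add atoms: none
Why: The aromatic Claisen rearrangement ([3,3]-shift, then tautomerisation) should deliver allyl to C8 rather than C6, because the C7–C8 bond has the higher double-bond character in the benzopyranone and C6 is buttressed by the 5-benzyloxy group, and it unmasks the 7-OH at the same time.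

Step 5
Reactants: 7 8-allyl-3,5,4'-tri-O-benzylkaempferol
Product: 9 lactol 3,5-bis(benzyloxy)-2-[4-(benzyloxy)phenyl]-8-hydroxy-8,9-dihydrofuro[2,3-h]chromen-4-one, via arylacetaldehyde 8 (not isolated)
Conditions: OsO4 (cat.), NaIO4, 2,6-lutidine, dioxane–H2O, rt
Reagents that add atoms: OsO4 (oxygen carrier), O=[Os](=O)(=O)=O; NaIO4 (terminal oxygen source), [Na+].[O-]I(=O)(=O)=O
Why: Lemieux–Johnson cleavage attacks the terminal alkene far faster than the tetrasubstituted push–pull C2=C3 bond, and aldehyde 8 is trapped by the neighbouring 7-OH as the five-membered lactol, whose new C8 centre is inconsequential because step 6 removes it.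

Step 6
Reactants: 9 lactol
Product: 10 lactone 3,5-bis(benzyloxy)-2-[4-(benzyloxy)phenyl]furo[2,3-h]chromene-4,8(9H)-dione
Conditions: Ag2CO3 on Celite, toluene, reflux
Reagents that add atoms: none
Why: Fétizon oxidation converts lactols into lactones under neutral conditions, which avoids acid-catalysed dehydration to the furan and leaves the benzyl ethers and the chromenone untouched.

Step 7
Reactants: 11 4-(benzyloxy)benzoic acid
Product: 12 4-(benzyloxy)benzoyl chloride
Conditions: (COCl)2, DMF (cat.), CH2Cl2, 0 °C to rt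
Reagents that add atoms: oxalyl chloride, O=C(Cl)C(=O)Cl
Why: Chloroiminium-catalysed acid chloride formation proceeds with gaseous by-products only and does not affect the benzyl ether.

Step 8
Reactants: 10 lactone; 12 4-(benzyloxy)benzoyl chloride
Product: 13 9-[4-(benzyloxy)benzoyl] lactone (enolised β-keto lactone)
Conditions: MgCl2, Et3N, MeCN–CH2Cl2, 0 °C to rt; cold dilute HCl work-up
Reagents that add atoms: none
Why: Soft-enolisation C-acylation (a crossed Claisen condensation through the magnesium enolate) should work because C9–H2 is acidified by the lactone carbonyl and the arene, the flat 2-oxidobenzofuran-type enolate is open at C9, and the magnesium chelate of the product blocks O-acylation and double acylation.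

Step 9
Reactants: 13 9-[4-(benzyloxy)benzoyl] lactone
Product: 14 (9R)-9-[4-(benzyloxy)benzoyl]-9-hydroxy lactone
Conditions: Ni(ClO4)2·6H2O (10 mol%), 4,6-dibenzofurandiyl-2,2'-bis(4-phenyloxazoline) [DBFOX/Ph, 11 mol%, using the enantiomer that gives 14], 4 Å MS, 2-(benzenesulfonyl)-3-phenyloxaziridine, CH2Cl2, rt
Reagents that add atoms: 2-(benzenesulfonyl)-3-phenyloxaziridine, O=S(=O)(N1OC1c1ccccc1)c1ccccc1
Why: In this catalytic enantioselective α-hydroxylation of a 1,3-dicarbonyl compound, two-point binding of the enolised β-keto lactone to the chiral nickel Lewis acid shields one face of the planar enolate, so that oxygen transfer from the N-sulfonyloxaziridine sets C9 as R (ligand enantiomer as in assumption 2), while the oxidant spares the chromenone C2=C3 bond and the benzyl ethers.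

Step 10
Reactants: 14 (9R)-9-aroyl-9-hydroxy lactone
Product: 17 methyl (8R,9R)-3,5-bis(benzyloxy)-2,8-bis[4-(benzyloxy)phenyl]-9-hydroxy-8-methoxy-4-oxo-8,9-dihydrofuro[2,3-h]chromene-9-carboxylate, via keto ester 15 (not isolated), via hemiketal 16 (not isolated)
Conditions: HCl (0.5 M) in dry MeOH, 3 Å MS, 40 °C
Reagents that add atoms: methanol, CO
Why: Acid-catalysed transesterification opens the activated aryl lactone to 15, the released 7-OH adds to the neighbouring aryl ketone (16), and ketal exchange through the aryl-stabilised oxocarbenium ion gives the methyl ketal under thermodynamic control with the C8 aryl group anti to CO2Me (8R); this is the ring transposition known for 3-acylbenzofuran-2(3H)-ones in acidic alcohol, stopped before dehydration by the C9 hydroxyl, and it breaks no bond to C9.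

Step 11
Reactants: 18 phloroglucinol
Product: 19 3,5-bis(benzyloxy)phenol
Conditions: BnBr (2 equiv), K2CO3, DMF, rt
Reagents that add atoms: benzyl bromide, BrCc1ccccc1
Why: Statistical Williamson etherification with two equivalents of bromide makes the diether the main component, which chromatography separates from the mono- and triether.

Step 12
Reactants: 19 3,5-bis(benzyloxy)phenol
Product: 20 3,5-bis(benzyloxy)-2-bromophenol
Conditions: NBS, CH2Cl2, −78 °C
Reagents that add atoms: N-bromosuccinimide, O=C1CCC(=O)N1Br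
Why: Electrophilic aromatic bromination at low temperature in a non-polar solvent goes ortho to the free OH (hydrogen-bonded delivery, two equivalent sites) rather than into the more crowded position between the two benzyloxy groups.

Step 13
Reactants: 20 3,5-bis(benzyloxy)-2-bromophenol
Product: 23 3,5-bis(benzyloxy)-2-(trimethylsilyl)phenyl trifluoromethanesulfonate, via silyl ether 21 (not isolated), via lithium phenoxide 22 (not isolated)
Conditions: (Me3Si)2NH, THF, 65 °C; evaporate; n-BuLi, THF, −78 °C; Tf2O, −78 °C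
Reagents that add atoms: hexamethyldisilazane, C[Si](C)(C)N[Si](C)(C)C; triflic anhydride, O=S(=O)(OS(=O)(=O)C(F)(F)F)C(F)(F)F
Why: O-silylation, bromine–lithium exchange and 1,3-O-to-C silyl migration (retro-Brook rearrangement) place silicon on C2 and free phenoxide 22 for triflation, the exchange at −78 °C outrunning benzylic deprotonation.

Step 14
Reactants: 17 methyl (8R,9R)-9-hydroxy-8-methoxy ketal ester; 23 3,5-bis(benzyloxy)-2-(trimethylsilyl)phenyl trifluoromethanesulfonate
Product: 27 (2S,8'R)-hexa-O-benzyl 8'-O-methyl ketal of the target, via potassium alkoxide 24 (not isolated), via aryne 25 (not isolated), via aryl anion 26 (not isolated)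
Conditions: KH (1.0 equiv), 18-crown-6, THF, 0 °C; then KF, slow addition of 23 (2 equiv), THF, rt
Reagents that add atoms: none
Why: Proposed new method: fluoride strips silicon from 23 and loss of triflate gives aryne 25, to which alkoxide 24 adds at the carbon remote from the neighbouring benzyloxy group (the more linear, more electrophilic end of the distorted triple bond), so that the charge of 26 sits ortho to that oxygen and is inductively stabilised. The carbanion then attacks the geminal methyl ester in a 5-exo-trig closure and expels methoxide, which forms O1–C7a and C3–C3a and closes the furanone with C3=O next to C4–O, as the target requires. The closest known reaction types are the aryne insertion–acylation annulations of salicylates (xanthones) and of α-amino esters (indolin-3-ones) and the addition of tert-butoxide to benzyne; an aliphatic tertiary α-hydroxy ester has not served as the partner. No stereocentre is made or broken: the four ligands of C9 keep their places (R in 17 reads S in 27 only because the CIP ranking changes) and C8 is a spectator. The step needs aryne regioselectivity, secured by the 3-benzyloxy group, and acylation faster than protonation, secured by the preformed alkoxide (H2 as sole by-product), the aprotic medium and the proximity imposed by the quaternary carbon. The methyl ketal removes the ketone that would open retro-Claisen and α-ketol pathways to the alkoxide, and it ties up O7 so that no phenoxide competes for the aryne.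

Step 15
Reactants: 27 (2S,8'R)-hexa-O-benzyl 8'-O-methyl ketal
Product: 29 target CNP0283000.1, via hexaphenol methyl ketal 28 (not isolated)
Conditions: H2 (1 atm), 10% Pd/C, THF–MeOH, rt; filter, concentrate; 0.5 M aq. HCl–THF, rt
Reagents that add atoms: water, O
Why: Hydrogenolysis cleaves the six aryl benzyl ethers but should spare the fully substituted benzylic C–O bonds at C2 and C8' (as it spares the C2–O bond of benzylated flavan-3-ols), and dilute acid then exchanges OMe for OH through the 4-hydroxyphenyl-stabilised oxocarbenium ion, the hemiketal settling by ring–chain equilibration in the 8'R form (aryl syn to O1, OH hydrogen-bonded to C3=O).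

Compound list
1 | kaempferol | O=c1c(O)c(-c2ccc(O)cc2)oc2cc(O)cc(O)c12 | starting material
2 | kaempferol 3,5,7,4'-tetraacetate | CC(=O)Oc1ccc(cc1)-c1oc2cc(OC(C)=O)cc(OC(C)=O)c2c(=O)c1OC(C)=O | intermediate
3 | kaempferol 3,5,4'-triacetate (free 7-OH) | CC(=O)Oc1ccc(cc1)-c1oc2cc(O)cc(OC(C)=O)c2c(=O)c1OC(C)=O | intermediate
4 | 7-O-allylkaempferol 3,5,4'-triacetate | C=CCOc1cc(OC(C)=O)c2c(=O)c(OC(C)=O)c(-c3ccc(OC(C)=O)cc3)oc2c1 | intermediate
5 | 7-O-allylkaempferol | C=CCOc1cc(O)c2c(=O)c(O)c(-c3ccc(O)cc3)oc2c1 | intermediate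
6 | 7-O-allyl-3,5,4'-tri-O-benzylkaempferol | C=CCOc1cc(OCc2ccccc2)c2c(=O)c(OCc3ccccc3)c(-c3ccc(OCc4ccccc4)cc3)oc2c1 | intermediate
7 | 8-allyl-3,5-bis(benzyloxy)-2-[4-(benzyloxy)phenyl]-7-hydroxychromen-4-one | C=CCc1c(O)cc(OCc2ccccc2)c2c(=O)c(OCc3ccccc3)c(-c3ccc(OCc4ccccc4)cc3)oc12 | intermediate
8 | 2-{3,5-bis(benzyloxy)-2-[4-(benzyloxy)phenyl]-7-hydroxy-4-oxochromen-8-yl}acetaldehyde | O=CCc1c(O)cc(OCc2ccccc2)c2c(=O)c(OCc3ccccc3)c(-c3ccc(OCc4ccccc4)cc3)oc12 | intermediate
9 | 3,5-bis(benzyloxy)-2-[4-(benzyloxy)phenyl]-8-hydroxy-8,9-dihydrofuro[2,3-h]chromen-4-one (lactol, C8 epimers) | OC1Cc2c(O1)cc(OCc1ccccc1)c1c(=O)c(OCc3ccccc3)c(-c3ccc(OCc4ccccc4)cc3)oc21 | intermediate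
10 | 3,5-bis(benzyloxy)-2-[4-(benzyloxy)phenyl]furo[2,3-h]chromene-4,8(9H)-dione (lactone) | O=C1Cc2c(O1)cc(OCc1ccccc1)c1c(=O)c(OCc3ccccc3)c(-c3ccc(OCc4ccccc4)cc3)oc21 | intermediate
11 | 4-(benzyloxy)benzoic acid | O=C(O)c1ccc(OCc2ccccc2)cc1 | starting material
12 | 4-(benzyloxy)benzoyl chloride | O=C(Cl)c1ccc(OCc2ccccc2)cc1 | intermediate
13 | 9-[4-(benzyloxy)benzoyl]-3,5-bis(benzyloxy)-2-[4-(benzyloxy)phenyl]furo[2,3-h]chromene-4,8(9H)-dione (drawn as keto form, enolised, C9 labile) | O=C1Oc2cc(OCc3ccccc3)c3c(=O)c(OCc4ccccc4)c(-c4ccc(OCc5ccccc5)cc4)oc3c2C1C(=O)c1ccc(OCc2ccccc2)cc1 | intermediate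
14 | (9R)-9-[4-(benzyloxy)benzoyl]-3,5-bis(benzyloxy)-2-[4-(benzyloxy)phenyl]-9-hydroxyfuro[2,3-h]chromene-4,8(9H)-dione | O=C1Oc2cc(OCc3ccccc3)c3c(=O)c(OCc4ccccc4)c(-c4ccc(OCc5ccccc5)cc4)oc3c2[C@@]1(O)C(=O)c1ccc(OCc2ccccc2)cc1 | intermediate
15 | methyl (2R)-2-{3,5-bis(benzyloxy)-2-[4-(benzyloxy)phenyl]-7-hydroxy-4-oxochromen-8-yl}-3-[4-(benzyloxy)phenyl]-2-hydroxy-3-oxopropanoate | COC(=O)[C@](O)(C(=O)c1ccc(OCc2ccccc2)cc1)c1c(O)cc(OCc2ccccc2)c2c(=O)c(OCc3ccccc3)c(-c3ccc(OCc4ccccc4)cc3)oc12 | intermediate
16 | methyl (9R)-3,5-bis(benzyloxy)-2,8-bis[4-(benzyloxy)phenyl]-8,9-dihydroxy-4-oxo-8,9-dihydrofuro[2,3-h]chromene-9-carboxylate (hemiketal, C8 labile) | O[C@]1(C(=O)OC)c2c(cc(OCc3ccccc3)c3c(=O)c(OCc4ccccc4)c(-c4ccc(OCc5ccccc5)cc4)oc23)OC1(O)c1ccc(OCc2ccccc2)cc1 | intermediate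
17 | methyl (8R,9R)-3,5-bis(benzyloxy)-2,8-bis[4-(benzyloxy)phenyl]-9-hydroxy-8-methoxy-4-oxo-8,9-dihydrofuro[2,3-h]chromene-9-carboxylate | O[C@]1(C(=O)OC)c2c(cc(OCc3ccccc3)c3c(=O)c(OCc4ccccc4)c(-c4ccc(OCc5ccccc5)cc4)oc23)O[C@]1(OC)c1ccc(OCc2ccccc2)cc1 | intermediate
18 | phloroglucinol | Oc1cc(O)cc(O)c1 | starting material
19 | 3,5-bis(benzyloxy)phenol | Oc1cc(OCc2ccccc2)cc(OCc2ccccc2)c1 | intermediate
20 | 3,5-bis(benzyloxy)-2-bromophenol | Oc1cc(OCc2ccccc2)cc(OCc2ccccc2)c1Br | intermediate
21 | [3,5-bis(benzyloxy)-2-bromophenoxy]trimethylsilane | C[Si](C)(C)Oc1cc(OCc2ccccc2)cc(OCc2ccccc2)c1Br | intermediate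
22 | lithium 3,5-bis(benzyloxy)-2-(trimethylsilyl)phenoxide | [Li+].[O-]c1cc(OCc2ccccc2)cc(OCc2ccccc2)c1[Si](C)(C)C | intermediate
23 | 3,5-bis(benzyloxy)-2-(trimethylsilyl)phenyl trifluoromethanesulfonate | C[Si](C)(C)c1c(OCc2ccccc2)cc(OCc2ccccc2)cc1OS(=O)(=O)C(F)(F)F | intermediate
24 | potassium alkoxide of 17 (8R,9R) | [K+].[O-][C@]1(C(=O)OC)c2c(cc(OCc3ccccc3)c3c(=O)c(OCc4ccccc4)c(-c4ccc(OCc5ccccc5)cc4)oc23)O[C@]1(OC)c1ccc(OCc2ccccc2)cc1 | intermediate
25 | 3,5-bis(benzyloxy)benzyne | C1#CC(OCc2ccccc2)=CC(OCc2ccccc2)=C1 | intermediate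
26 | potassium aryl anion: (8R,9R)-9-[3,5-bis(benzyloxy)phenoxy] ester metallated at the ring carbon between the ether oxygen and the 3-benzyloxy group | [K+].[c-]1c(OCc2ccccc2)cc(OCc2ccccc2)cc1O[C@]1(C(=O)OC)c2c(cc(OCc3ccccc3)c3c(=O)c(OCc4ccccc4)c(-c4ccc(OCc5ccccc5)cc4)oc23)O[C@]1(OC)c1ccc(OCc2ccccc2)cc1 | intermediate
27 | (2S,8'R)-3',4,5',6-tetrakis(benzyloxy)-2',8'-bis[4-(benzyloxy)phenyl]-8'-methoxyspiro[1-benzofuran-2,9'-furo[2,3-h]chromene]-3,4'(8'H)-dione | O=C1c2c(OCc3ccccc3)cc(OCc3ccccc3)cc2O[C@@]12c1c(cc(OCc3ccccc3)c3c(=O)c(OCc4ccccc4)c(-c4ccc(OCc5ccccc5)cc4)oc13)O[C@]2(OC)c1ccc(OCc2ccccc2)cc1 | intermediate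
28 | (2S,8'R)-3',4,5',6-tetrahydroxy-2',8'-bis(4-hydroxyphenyl)-8'-methoxyspiro[1-benzofuran-2,9'-furo[2,3-h]chromene]-3,4'(8'H)-dione | O=C1c2c(O)cc(O)cc2O[C@@]12c1c(cc(O)c3c(=O)c(O)c(-c4ccc(O)cc4)oc13)O[C@]2(OC)c1ccc(O)cc1 | intermediate
29 | (2S,8'R)-3',4,5',6,8'-pentahydroxy-2',8'-bis(4-hydroxyphenyl)spiro[1-benzofuran-2,9'-furo[2,3-h]chromene]-3,4'(8'H)-dione (CNP0283000.1) | O=C1c2c(O)cc(O)cc2O[C@@]12c1c(cc(O)c3c(=O)c(O)c(-c4ccc(O)cc4)oc13)O[C@]2(O)c1ccc(O)cc1 | target

Total step count: 15. Longest linear sequence: 11 steps from kaempferol (steps 1 to 6, 8 to 10, 14, 15).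

Steps most likely to fail

Step 14 (aryne annulation).
- What may go wrong: the crowded, ester-stabilised alkoxide may add sluggishly, so that the aryne is consumed by fluoride, by released methoxide or by itself. The aryl anion may also be quenched before it acylates.
- Fallback, from lactone 10, returning at target 29: the two acyl carbons on C9 are brought in the opposite order. C3–C3a then arrives preformed in the acylating agent, and O1–C7a is closed by an intramolecular SNAr reaction. All reaction types are known.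
- Commercial 5-fluororesorcinol is benzylated (BnBr, K2CO3, DMF) to 1,3-bis(benzyloxy)-5-fluorobenzene F1.
- Vilsmeier–Haack formylation (POCl3, DMF), ortho to fluorine and para to one benzyloxy group, gives 2,4-bis(benzyloxy)-6-fluorobenzaldehyde F2.
- Pinnick oxidation (NaClO2, NaH2PO4, 2-methyl-2-butene) gives 2,4-bis(benzyloxy)-6-fluorobenzoic acid F3, and (COCl)2 converts it into 2,4-bis(benzyloxy)-6-fluorobenzoyl chloride F4.
- Under the conditions of step 8, F4 acylates 10 to the 9-(fluoroaroyl) lactone F5.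
- Hydroxylation as in step 9 with the appropriate enantiomer of the ligand gives the (9S)-9-hydroxy lactone F6.
- Cs2CO3 in DMF closes the furanone by displacement of the ketone-activated ortho fluoride and gives the (2S)-spiro lactone F7.
- 4-(Benzyloxy)phenylmagnesium bromide (1 equiv, THF, −78 °C) adds once to the aryl lactone carbonyl, the most electrophilic one present. The adduct closes to the (2S,8'R)-hemiketal hexabenzyl ether F8.
- Hydrogenolysis as in step 15, without the acid stage, gives 29.

Step 9 (enantioselective hydroxylation).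
- What may go wrong: poor facial selectivity on the flat, extended enolate, or slow turnover through product binding to nickel.
- Fallback, from 13, returning at 17: resolution replaces catalyst control.
- 13 is hydroxylated with the same oxaziridine and catalytic Et3N but no chiral catalyst. This gives 14 together with its enantiomer, the (9S)-hydroxy lactone F9.
- The racemate is carried through step 10 to 17 together with the (8S,9S)-ketal ester F10.
- The two enantiomers are separated by preparative chromatography on a chiral stationary phase, and the absolute configuration is assigned by X-ray analysis before 17 enters step 14.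

Step 10 (lactone-to-ketal transposition).
- What may go wrong: the gem-disubstituted lactone may resist methanolysis. Compound 14 may ring-expand by an α-ketol acyl shift, or lose the aroyl group by retro-Claisen cleavage, before the ketal is locked.
- Fallback, from lactone 10, returning at 17: the lactone is opened before C9 is loaded.
- K2CO3 in MeOH at 0 °C gives the methyl (7-hydroxychromen-8-yl)acetate F11.
- MOMCl and i-Pr2NEt in CH2Cl2 cap the phenol as the 7-O-methoxymethyl ether F12.
- LiHMDS (2.2 equiv) and 12 in THF at −78 °C give, by crossed Claisen condensation, the β-keto ester F13.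
- Hydroxylation under the conditions of step 9 (ligand enantiomer chosen for this substrate) gives the (2R)-α-hydroxy-β-keto ester F14.
- Methanolic HCl as in step 10 removes the methoxymethyl group and ketalises in one pot, through 15 and 16, to give 17.

Further compounds
F1 | step 14 | 1,3-bis(benzyloxy)-5-fluorobenzene | Fc1cc(OCc2ccccc2)cc(OCc2ccccc2)c1
F2 | step 14 | 2,4-bis(benzyloxy)-6-fluorobenzaldehyde | O=Cc1c(F)cc(OCc2ccccc2)cc1OCc1ccccc1
F3 | step 14 | 2,4-bis(benzyloxy)-6-fluorobenzoic acid | O=C(O)c1c(F)cc(OCc2ccccc2)cc1OCc1ccccc1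
F4 | step 14 | 2,4-bis(benzyloxy)-6-fluorobenzoyl chloride | O=C(Cl)c1c(F)cc(OCc2ccccc2)cc1OCc1ccccc1
F5 | step 14 | 9-[2,4-bis(benzyloxy)-6-fluorobenzoyl]-3,5-bis(benzyloxy)-2-[4-(benzyloxy)phenyl]furo[2,3-h]chromene-4,8(9H)-dione | O=C1Oc2cc(OCc3ccccc3)c3c(=O)c(OCc4ccccc4)c(-c4ccc(OCc5ccccc5)cc4)oc3c2C1C(=O)c1c(F)cc(OCc2ccccc2)cc1OCc1ccccc1
F6 | step 14 | (9S)-9-[2,4-bis(benzyloxy)-6-fluorobenzoyl]-3,5-bis(benzyloxy)-2-[4-(benzyloxy)phenyl]-9-hydroxyfuro[2,3-h]chromene-4,8(9H)-dione | O=C1Oc2cc(OCc3ccccc3)c3c(=O)c(OCc4ccccc4)c(-c4ccc(OCc5ccccc5)cc4)oc3c2[C@]1(O)C(=O)c1c(F)cc(OCc2ccccc2)cc1OCc1ccccc1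
F7 | step 14 | (2S)-3',4,5',6-tetrakis(benzyloxy)-2'-[4-(benzyloxy)phenyl]spiro[1-benzofuran-2,9'-furo[2,3-h]chromene]-3,4',8'-trione | O=C1c2c(OCc3ccccc3)cc(OCc3ccccc3)cc2O[C@@]12c1c(cc(OCc3ccccc3)c3c(=O)c(OCc4ccccc4)c(-c4ccc(OCc5ccccc5)cc4)oc13)OC2=O
F8 | step 14 | (2S,8'R)-3',4,5',6-tetrakis(benzyloxy)-2',8'-bis[4-(benzyloxy)phenyl]-8'-hydroxyspiro[1-benzofuran-2,9'-furo[2,3-h]chromene]-3,4'(8'H)-dione | O=C1c2c(OCc3ccccc3)cc(OCc3ccccc3)cc2O[C@@]12c1c(cc(OCc3ccccc3)c3c(=O)c(OCc4ccccc4)c(-c4ccc(OCc5ccccc5)cc4)oc13)O[C@]2(O)c1ccc(OCc2ccccc2)cc1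
F9 | step 9 | (9S)-9-[4-(benzyloxy)benzoyl]-3,5-bis(benzyloxy)-2-[4-(benzyloxy)phenyl]-9-hydroxyfuro[2,3-h]chromene-4,8(9H)-dione (enantiomer of 14) | O=C1Oc2cc(OCc3ccccc3)c3c(=O)c(OCc4ccccc4)c(-c4ccc(OCc5ccccc5)cc4)oc3c2[C@]1(O)C(=O)c1ccc(OCc2ccccc2)cc1
F10 | step 9 | methyl (8S,9S)-3,5-bis(benzyloxy)-2,8-bis[4-(benzyloxy)phenyl]-9-hydroxy-8-methoxy-4-oxo-8,9-dihydrofuro[2,3-h]chromene-9-carboxylate (enantiomer of 17) | O[C@@]1(C(=O)OC)c2c(cc(OCc3ccccc3)c3c(=O)c(OCc4ccccc4)c(-c4ccc(OCc5ccccc5)cc4)oc23)O[C@@]1(OC)c1ccc(OCc2ccccc2)cc1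
F11 | step 10 | methyl 2-{3,5-bis(benzyloxy)-2-[4-(benzyloxy)phenyl]-7-hydroxy-4-oxochromen-8-yl}acetate | COC(=O)Cc1c(O)cc(OCc2ccccc2)c2c(=O)c(OCc3ccccc3)c(-c3ccc(OCc4ccccc4)cc3)oc12
F12 | step 10 | methyl 2-{3,5-bis(benzyloxy)-2-[4-(benzyloxy)phenyl]-7-(methoxymethoxy)-4-oxochromen-8-yl}acetate | COC(=O)Cc1c(OCOC)cc(OCc2ccccc2)c2c(=O)c(OCc3ccccc3)c(-c3ccc(OCc4ccccc4)cc3)oc12
F13 | step 10 | methyl 2-{3,5-bis(benzyloxy)-2-[4-(benzyloxy)phenyl]-7-(methoxymethoxy)-4-oxochromen-8-yl}-3-[4-(benzyloxy)phenyl]-3-oxopropanoate | COC(=O)C(C(=O)c1ccc(OCc2ccccc2)cc1)c1c(OCOC)cc(OCc2ccccc2)c2c(=O)c(OCc3ccccc3)c(-c3ccc(OCc4ccccc4)cc3)oc12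
F14 | step 10 | methyl (2R)-2-{3,5-bis(benzyloxy)-2-[4-(benzyloxy)phenyl]-7-(methoxymethoxy)-4-oxochromen-8-yl}-3-[4-(benzyloxy)phenyl]-2-hydroxy-3-oxopropanoate | COC(=O)[C@](O)(C(=O)c1ccc(OCc2ccccc2)cc1)c1c(OCOC)cc(OCc2ccccc2)c2c(=O)c(OCc3ccccc3)c(-c3ccc(OCc4ccccc4)cc3)oc12
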